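I start with the side product.

| flask | starting material | coupling partner | second reagent | third reagent | temperature | remark | time |
|---|---|---|---|---|---|---|---|
| Monday's | 0.15 M | 0.40 M | 0.12 M | 0.18 M | 0 °C | run made earlier |  |
| elm | 0.10 M | 0.400 M | 0.120 M | 0.180 M | 0 °C |  | 2.0 h |
| larch | 0.10 M | 0.400 M | 0.120 M | 0.180 M | −40 °C |  | 2.0 h |
| cedar | 0.10 M | 0.400 M | 0.120 M | 0.180 M | 20 °C |  | 2.0 h |
| birch | 0.10 M | 0.400 M | 0.120 M | 0.180 M | −20 °C |  | 2.0 h |

- Monday's (time / min: target / %, side product / %): 1.50: 0.6, 8.5; 4.00: 0, 18.6; 8.00: 4.0, 25.8; 12.0: 9.6, 29.5

(each reading ± 1 percentage point)

- the earlier runs do not show what temperature does; that part of a forecast is a guess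

1. the flask that comes out highest in share of target in all that became target or side product, or "all alike" when all lie within 1.5 percentage points (elm / larch / cedar / birch / all alike)
2. share of target in all that became target or side product, elm
3. share of target in all that became target or side product, larch
4. share of target in all that became target or side product, cedar
5. share of target in all that became target or side product, birch

Monday's side product rises in shrinking steps: over equal intervals each step is 0.514 of the one before. Read as one exponential, this gives the first rung, a lifetime of 6.01 min, and a ceiling of 33.4 % of the charge. Both are readings and carry their scatter. The target comes next: it still reads 0 % at 4.00 min and climbs later. At its pace between 8.00 min and 12.0 min, the remaining 66.6 % of the charge needs 47.6 min, which is a slower rung. The last rung is the 2.0 h of elm, longer than both, so at its end elm should show the split made on the first rung.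

I take the side product to come from starting material + second reagent, and the rest of the charge to leave with the coupling partner. Then side product over rest equals σ times c(second reagent) over c(coupling partner). With each reagent at its mean over the first rung, Monday's ceiling gives 1.85 for σ, a reading with the same scatter. σ is the selectivity factor: the rate constant of the side-product step over that of the step with the coupling partner. For elm, the first round, with Monday's ceiling in the means, gives 34.3 %. Putting that back in gives 34.1 %. So I expect that much side product in elm and, if what is not side product turns into target, a target share of 65.9 %. The runs show nothing of temperature, so I read σ for 0 °C and give no number of my own for larch, birch and cedar.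

The forecast names elm, with 67 % (58 % to 75 %) for elm, 5 % for larch, 64 % for cedar and 35 % for birch, noting that “The target shows a clear lag”.

The flasks give 46.8 % for elm, 5.64 % for larch, 39.9 % for cedar and 37.6 % for birch, so the highest is elm.

    third reagent + intermediate B → target (k = 0.504 M⁻¹ min⁻¹, Ea = 44.0 kJ mol⁻¹)
    starting material + second reagent → side product (k = 0.137 M⁻¹ min⁻¹, Ea = 40.0 kJ mol⁻¹)
    starting material + coupling partner → intermediate A (k = 0.0429 M⁻¹ min⁻¹, Ea = 47.0 kJ mol⁻¹)
    intermediate A → decomposed reagent (k = 0.00276 min⁻¹, Ea = 74.0 kJ mol⁻¹)
    2 starting material → homo dimer (k = 2.10 × 10⁻⁴ M⁻¹ min⁻¹, Ea = 72.0 kJ mol⁻¹)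
    second reagent + intermediate A → intermediate B (k = 0.144 M⁻¹ min⁻¹, Ea = 42.0 kJ mol⁻¹)
    (constants at −20 °C)

Elm holds 38.0 % side product against my 34.1 %, but target 33.4 % and decomposed reagent 28.3 %. In elm half of the side-product turnover up to 2.0 h is done by 0.0713 h, and half of the turnover of second reagent + intermediate A into intermediate B by 0.246 h, which is later. With 1.0 M of coupling partner, σ gives a side product of 16.5 % of the charge, then 17.7 %, and that neighbour of elm holds 21.0 % side product.

Readings and results are simulated on assumed constants, and the scatter is random.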